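**Retrosynthetic overview**
1. The target (achiral) is reached by hydrogenolysis of three benzyl ethers (O3', O5, O7) after bis-sulfation of a 3,4'-diol; O3 and O4' travel as MOM ethers until then.
2. The strategy rests on ring A: its oxygens on C5 and C7 are 1,3-related and flank the ring-fusion bond C4a–C8a. Ring A is therefore cut at C4a–C5 and C8–C8a into a 1,3-dioxygenated four-carbon diene and the C5=C6 bond of a 5-bromo-4-pyranone, whose bromine sits on the future C4a.
3. The bromopyranone (ring C, with ring B on C2) comes from a 2-aryl-3-hydroxy-4-pyranone, made from an aryl furyl carbinol by Achmatowicz ring expansion, epoxidation and acid rearrangement.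
4. The diene comes from methyl acetoacetate by two silylations.
5. Ring order: ring B (bought) → ring C (furan to pyranone) → ring A (annulation and aromatization).

Key step: step 12

Assumption: sulfate monoesters are named and drawn as free hydrogen sulfates (they would be handled as pyridinium or sodium salts, the acid form being released by cold H+-form ion exchange), and compounds 6–9, 12 and 19 are racemates or diastereomer mixtures whose stereocentres are all erased later, so their SMILES carry no configuration.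

**Step 1**
Reactants: 1 3,4-dihydroxybenzaldehyde
Product: 2 3-hydroxy-4-(methoxymethoxy)benzaldehyde
Conditions: MOMCl (1.05 equiv), K2CO3 (1.1 equiv), acetone, 0 °C → rt
Reagents that add atoms: chloromethyl methyl ether, COCCl
Why: Williamson etherification; the 4-hydroxyl, para to the formyl group, is the more acidic phenol, so with one equivalent of base and MOMCl its phenoxide should be alkylated selectively.

**Step 2**
Reactants: 2 3-hydroxy-4-(methoxymethoxy)benzaldehyde
Product: 3 3-(benzyloxy)-4-(methoxymethoxy)benzaldehyde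
Conditions: BnBr (1.2 equiv), K2CO3 (1.5 equiv), DMF, rt
Reagents that add atoms: benzyl bromide, BrCc1ccccc1
Why: Williamson etherification of the remaining phenol; the aldehyde and the MOM acetal are inert to K2CO3 and BnBr.

**Step 3**
Reactants: 4 furan; 3 3-(benzyloxy)-4-(methoxymethoxy)benzaldehyde
Product: 6 [3-(benzyloxy)-4-(methoxymethoxy)phenyl](furan-2-yl)methanol (racemic), via 2-lithiofuran 5 (not isolated)
Conditions: furan (1.5 equiv), n-BuLi (1.3 equiv), THF, −78 → 0 °C; then 3, −78 °C → rt; H2O
Reagents that add atoms: none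
Why: Furan is lithiated at C2 next to the ring oxygen and the organolithium adds 1,2 to the aldehyde; the carbinol centre forms racemic and is erased in step 7.

**Step 4**
Reactants: 6 [3-(benzyloxy)-4-(methoxymethoxy)phenyl](furan-2-yl)methanol
Product: 7 2-[3-(benzyloxy)-4-(methoxymethoxy)phenyl]-6-hydroxy-2H-pyran-3(6H)-one (racemic cis/trans mixture)
Conditions: NBS (1.05 equiv), NaHCO3 (2 equiv), THF/H2O (4:1), 0 °C
Reagents that add atoms: water, O
Why: Achmatowicz rearrangement: NBS and water oxidize the furan, the ring opens and recloses through the carbinol oxygen to the 6-hydroxypyranone; the furan is far more reactive towards NBS than the alkoxyarene, and the new anomeric centre forms as a mixture that does not matter.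

**Step 5**
Reactants: 7 2-[3-(benzyloxy)-4-(methoxymethoxy)phenyl]-6-hydroxy-2H-pyran-3(6H)-one
Product: 8 2-[3-(benzyloxy)-4-(methoxymethoxy)phenyl]-6-methoxy-2H-pyran-3(6H)-one (racemic cis/trans mixture)
Conditions: MeI (5 equiv), Ag2O (1.5 equiv), CH2Cl2, rt, dark
Reagents that add atoms: iodomethane, CI
Why: Purdie O-methylation of the anomeric hydroxyl under non-basic conditions fixes the ring as its methyl acetal, so that it cannot open during the alkaline epoxidation.

**Step 6**
Reactants: 8 2-[3-(benzyloxy)-4-(methoxymethoxy)phenyl]-6-methoxy-2H-pyran-3(6H)-one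
Product: 9 4-[3-(benzyloxy)-4-(methoxymethoxy)phenyl]-2-methoxy-3,7-dioxabicyclo[4.1.0]heptan-5-one (diastereomer mixture)
Conditions: 30% H2O2, NaOH (0.2 equiv), MeOH, −10 → 0 °C
Reagents that add atoms: hydrogen peroxide, OO
Why: Weitz–Scheffer nucleophilic epoxidation of the enone C4=C5 bond, expected anti to the C6 methoxy group; the configuration is irrelevant because all four sp3 centres are lost in step 7.

**Step 7**
Reactants: 9 4-[3-(benzyloxy)-4-(methoxymethoxy)phenyl]-2-methoxy-3,7-dioxabicyclo[4.1.0]heptan-5-one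
Product: 10 2-[3-(benzyloxy)-4-hydroxyphenyl]-3-hydroxy-4H-pyran-4-one
Conditions: 2 M HCl, iPrOH/H2O (1:1), 70 °C
Reagents that add atoms: none
Why: Acid-catalysed isomerization of the α,β-epoxy ketone to the diosphenol, β-elimination of methanol from C6 and enolization of the benzylic C2–H aromatize the ring to the 3-hydroxy-4-pyranone (the rearrangement by which maltol is made from the 2-methyl analogue), and the aryl MOM ether is hydrolysed in the same operation.

**Step 8**
Reactants: 10 2-[3-(benzyloxy)-4-hydroxyphenyl]-3-hydroxy-4H-pyran-4-one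
Product: 11 2-[3-(benzyloxy)-4-(methoxymethoxy)phenyl]-3-(methoxymethoxy)-4H-pyran-4-one
Conditions: MOMCl (3 equiv), iPr2NEt (4 equiv), CH2Cl2, 0 °C → rt
Reagents that add atoms: chloromethyl methyl ether, COCCl
Why: O-alkylation of the enolic 3-hydroxyl and of the 4'-phenol with MOMCl and an amine base gives the bis-acetal that later allows both oxygens to be freed together.

**Step 9**
Reactants: 11 2-[3-(benzyloxy)-4-(methoxymethoxy)phenyl]-3-(methoxymethoxy)-4H-pyran-4-one
Product: 13 2-[3-(benzyloxy)-4-(methoxymethoxy)phenyl]-5-bromo-3-(methoxymethoxy)-4H-pyran-4-one, via dibromide 12 (not isolated)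
Conditions: Br2 (1.05 equiv), CH2Cl2, −40 °C; then Et3N (2.5 equiv), −40 °C → rt
Reagents that add atoms: bromine, BrBr
Why: Bromine adds across the C5=C6 enol ether bond of the vinylogous ester and Et3N then removes the acidic C5–H with loss of the C6 bromide (addition–elimination, the usual entry to 3-bromo-4-pyranones and 3-bromochromones); the fully substituted C2=C3 bond can add bromine only reversibly, and at −40 °C ring B, deactivated by conjugation with the pyranone, should not compete.

**Step 10**
Reactants: 14 methyl acetoacetate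
Product: 15 methyl 3-(trimethylsilyloxy)but-2-enoate (E/Z mixture)
Conditions: Me3SiCl (1.2 equiv), Et3N (1.3 equiv), hexane, rt
Reagents that add atoms: chlorotrimethylsilane, C[Si](C)(C)Cl
Why: O-silylation of the enol form of the β-keto ester gives the silyl enol ether; its geometry disappears in the next step.

**Step 11**
Reactants: 15 methyl 3-(trimethylsilyloxy)but-2-enoate
Product: 17 (1Z)-1-methoxy-1,3-bis(trimethylsilyloxy)buta-1,3-diene, via lithium dienolate 16 (not isolated)
Conditions: LiN(iPr)2 (1.1 equiv), THF, −78 °C; then Me3SiCl (1.2 equiv), −78 °C → rt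
Reagents that add atoms: chlorotrimethylsilane, C[Si](C)(C)Cl
Why: γ-Deprotonation of the silyl enol ether gives the extended ester enolate, which is silylated on oxygen to the ketene acetal diene; the C1=C2 geometry has no influence on the annulation.

**Step 12**
Reactants: 13 2-[3-(benzyloxy)-4-(methoxymethoxy)phenyl]-5-bromo-3-(methoxymethoxy)-4H-pyran-4-one; 17 (1Z)-1-methoxy-1,3-bis(trimethylsilyloxy)buta-1,3-diene
Product: 21 2-[3-(benzyloxy)-4-(methoxymethoxy)phenyl]-5,7-dihydroxy-3-(methoxymethoxy)-4H-chromen-4-one, via silyloxypyrylium triflate 18 (not isolated), via bromo cycloadduct 19 (not isolated), via bis(trimethylsilyl) ether 20 (not isolated)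
Conditions: t-BuMe2SiOTf (1.3 equiv), 2,6-lutidine (3 equiv), CH2Cl2, −78 °C; 17 (2 equiv), −78 → 0 °C; then K2CO3, MeOH, 0 °C
Reagents that add atoms: none
Why: Proposed new method: O-silylation of the C4 carbonyl turns 13 into pyrylium 18, whose free C6 is attacked by the CH2 terminus of diene 17 (Mukaiyama–Michael addition, bond C8–C8a), and the resulting 5-bromo silyl dienol ether closes through C5 onto the ketene-acetal-derived oxocarbenium carbon (bond C4a–C5, 6-exo-trig), so that ring A forms by a stepwise polar [4+2] annulation to give adduct 19. The silyl triflate should then ionize the mixed ketal at C5 with loss of the methoxy group as its silyl ether, C8 loses a proton, and the now allylic, doubly oxygen-stabilized C4a–Br bond ionizes to an arenium ion that loses H-8a (taken up by lutidine), giving bis-silyl ether 20, which carbonate methanolysis converts into 21. The closest known reaction types are the Diels–Alder and aromatization sequence of 1-alkoxy-1,3-bis(silyloxy)dienes with 2-haloquinones and the silyl-triflate-mediated conjugate addition of silyl enol ethers and of such dienes to 4-pyranones and chromones; ring closure at the halogen-bearing carbon of a 5-bromo-4-pyranone has not been shown. No stereocentre survives, because those of 19 are lost on aromatization. The step needs regioselectivity (oxygens at C5 and C7) and attack at C6 rather than C2: the diene is nucleophilic at its CH2 end, C2 of the pyrylium is blocked by the aryl group, and the bromine marks C5 as the carbon that becomes C4a and serves as the leaving group. The low temperature, the bulky silyl triflate and the lutidine buffer are chosen so that the two MOM ethers should survive.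

**Step 13**
Reactants: 21 2-[3-(benzyloxy)-4-(methoxymethoxy)phenyl]-5,7-dihydroxy-3-(methoxymethoxy)-4H-chromen-4-one
Product: 22 5,7-bis(benzyloxy)-2-[3-(benzyloxy)-4-(methoxymethoxy)phenyl]-3-(methoxymethoxy)-4H-chromen-4-one
Conditions: BnBr (3 equiv), K2CO3 (4 equiv), Bu4NI (0.1 equiv), DMF, 70 °C
Reagents that add atoms: benzyl bromide, BrCc1ccccc1
Why: Williamson etherification of both phenols; the chelated 5-hydroxyl needs excess BnBr, iodide catalysis and warming, and the MOM ethers are stable to base.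

**Step 14**
Reactants: 22 5,7-bis(benzyloxy)-2-[3-(benzyloxy)-4-(methoxymethoxy)phenyl]-3-(methoxymethoxy)-4H-chromen-4-one
Product: 23 5,7-bis(benzyloxy)-2-[3-(benzyloxy)-4-hydroxyphenyl]-3-hydroxy-4H-chromen-4-one
Conditions: 3 M HCl, MeOH/THF (1:1), 45 °C
Reagents that add atoms: none
Why: Acid-catalysed acetal exchange with methanol should remove both MOM ethers and leave the three benzyl ethers, freeing exactly the two hydroxyls that are to be sulfated.

**Step 15**
Reactants: 23 5,7-bis(benzyloxy)-2-[3-(benzyloxy)-4-hydroxyphenyl]-3-hydroxy-4H-chromen-4-one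
Product: 24 5,7-bis(benzyloxy)-2-[3-(benzyloxy)-4-(sulfooxy)phenyl]-4-oxo-4H-chromen-3-yl hydrogen sulfate
Conditions: SO3·pyridine (10 equiv), pyridine, 45 °C
Reagents that add atoms: sulfur trioxide–pyridine complex, [O-]S(=O)(=O)[n+]1ccccc1
Why: O-sulfonation of the 4'-phenol and of the enolic 3-hydroxyl by excess SO3–pyridine; no other free hydroxyl is present, so the sulfation pattern is fixed by the protecting groups.

**Step 16**
Reactants: 24 5,7-bis(benzyloxy)-2-[3-(benzyloxy)-4-(sulfooxy)phenyl]-4-oxo-4H-chromen-3-yl hydrogen sulfate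
Product: 25 quercetin 3,4'-bissulfate
Conditions: H2 (1 atm), 10% Pd/C, MeOH/THF, rt; then H+-form sulfonic acid resin, H2O, 0 °C, freeze-drying
Reagents that add atoms: none
Why: Hydrogenolysis of the three benzyl ethers over Pd/C at near-neutral pH, conditions under which aryl sulfate monoesters and the flavonol C2=C3 bond should persist; cold ion exchange then gives the free bis(hydrogen sulfate).

**Compound list**
1 | 3,4-dihydroxybenzaldehyde | O=Cc1ccc(O)c(O)c1 | starting material
2 | 3-hydroxy-4-(methoxymethoxy)benzaldehyde | O=Cc1ccc(OCOC)c(O)c1 | intermediate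
3 | 3-(benzyloxy)-4-(methoxymethoxy)benzaldehyde | O=Cc1ccc(OCOC)c(OCc2ccccc2)c1 | intermediate
4 | furan | c1ccoc1 | starting material
5 | 2-lithiofuran | [Li]c1ccco1 | intermediate (not isolated)
6 | [3-(benzyloxy)-4-(methoxymethoxy)phenyl](furan-2-yl)methanol, racemic | OC(c1ccco1)c1ccc(OCOC)c(OCc2ccccc2)c1 | intermediate
7 | 2-[3-(benzyloxy)-4-(methoxymethoxy)phenyl]-6-hydroxy-2H-pyran-3(6H)-one, racemic cis/trans mixture | O=C1C=CC(O)OC1c1ccc(OCOC)c(OCc2ccccc2)c1 | intermediate
8 | 2-[3-(benzyloxy)-4-(methoxymethoxy)phenyl]-6-methoxy-2H-pyran-3(6H)-one, racemic cis/trans mixture | O=C1C=CC(OC)OC1c1ccc(OCOC)c(OCc2ccccc2)c1 | intermediate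
9 | 4-[3-(benzyloxy)-4-(methoxymethoxy)phenyl]-2-methoxy-3,7-dioxabicyclo[4.1.0]heptan-5-one, diastereomer mixture | O=C1C2OC2C(OC)OC1c1ccc(OCOC)c(OCc2ccccc2)c1 | intermediate
10 | 2-[3-(benzyloxy)-4-hydroxyphenyl]-3-hydroxy-4H-pyran-4-one | O=c1ccoc(-c2ccc(O)c(OCc3ccccc3)c2)c1O | intermediate
11 | 2-[3-(benzyloxy)-4-(methoxymethoxy)phenyl]-3-(methoxymethoxy)-4H-pyran-4-one | O=c1ccoc(-c2ccc(OCOC)c(OCc3ccccc3)c2)c1OCOC | intermediate
12 | 2-[3-(benzyloxy)-4-(methoxymethoxy)phenyl]-5,6-dibromo-3-(methoxymethoxy)-5,6-dihydro-4H-pyran-4-one, racemic, trans expected | O=C1C(Br)C(Br)OC(-c2ccc(OCOC)c(OCc3ccccc3)c2)=C1OCOC | intermediate (not isolated)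
13 | 2-[3-(benzyloxy)-4-(methoxymethoxy)phenyl]-5-bromo-3-(methoxymethoxy)-4H-pyran-4-one | O=c1c(Br)coc(-c2ccc(OCOC)c(OCc3ccccc3)c2)c1OCOC | intermediate
14 | methyl acetoacetate | COC(=O)CC(C)=O | starting material
15 | methyl 3-(trimethylsilyloxy)but-2-enoate, E/Z mixture | COC(=O)C=C(C)O[Si](C)(C)C | intermediate
16 | lithium 1-methoxy-3-(trimethylsilyloxy)buta-1,3-dien-1-olate | CO/C([O-])=C/C(=C)O[Si](C)(C)C.[Li+] | intermediate (not isolated)
17 | (1Z)-1-methoxy-1,3-bis(trimethylsilyloxy)buta-1,3-diene | CO/C(O[Si](C)(C)C)=C/C(=C)O[Si](C)(C)C | intermediate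
18 | 2-[3-(benzyloxy)-4-(methoxymethoxy)phenyl]-5-bromo-4-(tert-butyldimethylsilyloxy)-3-(methoxymethoxy)pyrylium trifluoromethanesulfonate | CC(C)(C)[Si](C)(C)Oc1c(Br)c[o+]c(-c2ccc(OCOC)c(OCc3ccccc3)c2)c1OCOC.[O-]S(=O)(=O)C(F)(F)F | intermediate (not isolated)
19 | 2-[3-(benzyloxy)-4-(methoxymethoxy)phenyl]-4a-bromo-5-methoxy-3-(methoxymethoxy)-5,7-bis(trimethylsilyloxy)-4a,5,8,8a-tetrahydro-4H-chromen-4-one, racemic, cis ring fusion expected | O=C1C(OCOC)=C(c2ccc(OCOC)c(OCc3ccccc3)c2)OC2CC(O[Si](C)(C)C)=CC(OC)(O[Si](C)(C)C)C12Br | intermediate (not isolated)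
20 | 2-[3-(benzyloxy)-4-(methoxymethoxy)phenyl]-3-(methoxymethoxy)-5,7-bis(trimethylsilyloxy)-4H-chromen-4-one | O=c1c(OCOC)c(-c2ccc(OCOC)c(OCc3ccccc3)c2)oc2cc(O[Si](C)(C)C)cc(O[Si](C)(C)C)c12 | intermediate (not isolated)
21 | 2-[3-(benzyloxy)-4-(methoxymethoxy)phenyl]-5,7-dihydroxy-3-(methoxymethoxy)-4H-chromen-4-one | O=c1c(OCOC)c(-c2ccc(OCOC)c(OCc3ccccc3)c2)oc2cc(O)cc(O)c12 | intermediate
22 | 5,7-bis(benzyloxy)-2-[3-(benzyloxy)-4-(methoxymethoxy)phenyl]-3-(methoxymethoxy)-4H-chromen-4-one | O=c1c(OCOC)c(-c2ccc(OCOC)c(OCc3ccccc3)c2)oc2cc(OCc3ccccc3)cc(OCc3ccccc3)c12 | intermediate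
23 | 5,7-bis(benzyloxy)-2-[3-(benzyloxy)-4-hydroxyphenyl]-3-hydroxy-4H-chromen-4-one | O=c1c(O)c(-c2ccc(O)c(OCc3ccccc3)c2)oc2cc(OCc3ccccc3)cc(OCc3ccccc3)c12 | intermediate
24 | 5,7-bis(benzyloxy)-2-[3-(benzyloxy)-4-(sulfooxy)phenyl]-4-oxo-4H-chromen-3-yl hydrogen sulfate | O=c1c(OS(=O)(=O)O)c(-c2ccc(OS(=O)(=O)O)c(OCc3ccccc3)c2)oc2cc(OCc3ccccc3)cc(OCc3ccccc3)c12 | intermediate
25 | quercetin 3,4'-bissulfate | O=c1c(OS(=O)(=O)O)c(-c2ccc(OS(=O)(=O)O)c(O)c2)oc2cc(O)cc(O)c12 | target

**Totals**
Total step count: 16. Longest linear sequence: 14 steps (steps 1–9 and 12–16, from 3,4-dihydroxybenzaldehyde); steps 10–11 form the diene branch.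

**Steps most likely to fail**

Step 12 (proposed new method). Four processes threaten it:
- The second C–C bond may fail to close after the conjugate addition, so that the intermediate loses HBr towards a 6-alkylated pyranone instead of ring A.
- The mixed ketal may lose silanolate instead of methoxide, which would leave the C5 oxygen methylated.
- Premature desilylation would allow ring C to open by a retro-oxa-Michael reaction.
- The MOM ethers may be cleaved by silyl triflate or silyl bromide.

The fallback uses known flavonol chemistry and sets out from aldehyde 3. Claisen–Schmidt condensation with purchased 1-[2,4-bis(benzyloxy)-6-hydroxyphenyl]ethan-1-one (KOH, EtOH, rt) should give the chalcone (E)-1-[2,4-bis(benzyloxy)-6-hydroxyphenyl]-3-[3-(benzyloxy)-4-(methoxymethoxy)phenyl]prop-2-en-1-one F1. Algar–Flynn–Oyamada oxidative cyclization (H2O2, NaOH, MeOH/THF, 0 °C) should then close ring C with the 3-hydroxyl in place, giving 5,7-bis(benzyloxy)-2-[3-(benzyloxy)-4-(methoxymethoxy)phenyl]-3-hydroxy-4H-chromen-4-one F2. HCl in MeOH/THF removes the MOM ether and delivers diol 23, where the route continues with step 15.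

Step 9. Bromine may be consumed by electrophilic substitution on ring B, or by addition to the electron-rich C2=C3 enol ether with loss of the 3-O-MOM group, instead of addition–elimination at C5=C6. The fallback changes the substrate so that both competing sites are electron-poorer, and sets out from diol 10. Acetylation (Ac2O, pyridine) gives 2-[4-(acetyloxy)-3-(benzyloxy)phenyl]-4-oxo-4H-pyran-3-yl acetate F3. Br2 in CH2Cl2 gives 2-[4-(acetyloxy)-3-(benzyloxy)phenyl]-5,6-dibromo-4-oxo-5,6-dihydro-4H-pyran-3-yl acetate F4, from which Et3N removes HBr to give 2-[4-(acetyloxy)-3-(benzyloxy)phenyl]-5-bromo-4-oxo-4H-pyran-3-yl acetate F5. Acid methanolysis (HCl, MeOH, 40 °C) gives 2-[3-(benzyloxy)-4-hydroxyphenyl]-5-bromo-3-hydroxy-4H-pyran-4-one F6, and MOMCl with iPr2NEt returns to bromopyranone 13.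

Step 15. Sulfation may stop at the 4'-monosulfate, because the 3-hydroxyl is chelated to the C4 carbonyl and flanked by ring B, and the enol-type 3-sulfate may hydrolyse while the dianion is isolated. The fallback installs both sulfates as neutral protected diesters and sets out from diol 23. 2,2,2-Trichloroethyl chlorosulfate with Et3N and DMAP in THF should give 5,7-bis(benzyloxy)-2-{3-(benzyloxy)-4-[(2,2,2-trichloroethoxy)sulfonyloxy]phenyl}-4-oxo-4H-chromen-3-yl 2,2,2-trichloroethyl sulfate F7, which can be purified on silica. Zn and HCO2NH4 in MeOH then unmask both sulfate monoesters to give 24, and the route continues with step 16.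

**Further compounds**
F1 | step 12 | (E)-1-[2,4-bis(benzyloxy)-6-hydroxyphenyl]-3-[3-(benzyloxy)-4-(methoxymethoxy)phenyl]prop-2-en-1-one | O=C(/C=C/c1ccc(OCOC)c(OCc2ccccc2)c1)c1c(O)cc(OCc2ccccc2)cc1OCc1ccccc1
F2 | step 12 | 5,7-bis(benzyloxy)-2-[3-(benzyloxy)-4-(methoxymethoxy)phenyl]-3-hydroxy-4H-chromen-4-one | O=c1c(O)c(-c2ccc(OCOC)c(OCc3ccccc3)c2)oc2cc(OCc3ccccc3)cc(OCc3ccccc3)c12
F3 | step 9 | 2-[4-(acetyloxy)-3-(benzyloxy)phenyl]-4-oxo-4H-pyran-3-yl acetate | O=c1ccoc(-c2ccc(OC(C)=O)c(OCc3ccccc3)c2)c1OC(C)=O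
F4 | step 9 | 2-[4-(acetyloxy)-3-(benzyloxy)phenyl]-5,6-dibromo-4-oxo-5,6-dihydro-4H-pyran-3-yl acetate | O=C1C(Br)C(Br)OC(-c2ccc(OC(C)=O)c(OCc3ccccc3)c2)=C1OC(C)=O
F5 | step 9 | 2-[4-(acetyloxy)-3-(benzyloxy)phenyl]-5-bromo-4-oxo-4H-pyran-3-yl acetate | O=c1c(Br)coc(-c2ccc(OC(C)=O)c(OCc3ccccc3)c2)c1OC(C)=O
F6 | step 9 | 2-[3-(benzyloxy)-4-hydroxyphenyl]-5-bromo-3-hydroxy-4H-pyran-4-one | O=c1c(Br)coc(-c2ccc(O)c(OCc3ccccc3)c2)c1O
F7 | step 15 | 5,7-bis(benzyloxy)-2-{3-(benzyloxy)-4-[(2,2,2-trichloroethoxy)sulfonyloxy]phenyl}-4-oxo-4H-chromen-3-yl 2,2,2-trichloroethyl sulfate | O=c1c(OS(=O)(=O)OCC(Cl)(Cl)Cl)c(-c2ccc(OS(=O)(=O)OCC(Cl)(Cl)Cl)c(OCc3ccccc3)c2)oc2cc(OCc3ccccc3)cc(OCc3ccccc3)c12
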